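**Retrosynthetic overview**

1. Target 13 is 7,4'-dihydroxyisoflavone carrying a (1Z,3R)-3,7-dimethylocta-1,6-dienyl chain at C3'. The Z-alkene is traced back to syn semi-hydrogenation of aryl alkyne 11, and 11 to Sonogashira coupling of aryl bromide 7 with alkyne 10.
2. Alkyne 10 comes from (R)-citronellal 8 by formal dehydration through enol nonaflate 9; the only stereocentre is taken from the chiral pool.
3. The strategy rests on the pyranone ring C (O1, C2, C3, C4, C4a, C8a). It is cut at C4–C4a, C2–C3 and O1–C2 into resorcinol 1 (ring A with O1 and the 7-OH), arylacetic acid 2 (C4, C3 and ring B with the bromide handle) and DMF 3 (C2).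
4. Ring order: rings A and B are bought, ring C is the only ring formed (step 1), and the acid-sensitive diene chain is attached only afterwards.

Key step: step 1

Remark: the target SMILES is read as a (1Z,3R) side chain. (R)-Citronellal has the same spatial arrangement at C3, and the CIP descriptor stays R in the enol nonaflate, the alkyne and the alkene.

**Route**

Step 1
Reactants: 1 resorcinol; 2 (3-bromo-4-hydroxyphenyl)acetic acid; 3 N,N-dimethylformamide
Product: 6 3-(3-bromo-4-hydroxyphenyl)-7-hydroxy-4H-chromen-4-one (3'-bromodaidzein), via deoxybenzoin 4 (not isolated), via enaminone 5 (not isolated)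
Conditions: BF3·OEt2 (neat, excess), 85 °C; cool, DMF (3); MsCl in DMF, 50 → 90 °C; ice-water
Reagents that add atoms: N,N-dimethylformamide (compound 3), CN(C)C=O
Why: BF3 activates acid 2 as an acylium equivalent and Friedel–Crafts acylation of resorcinol forms C4–C4a, the ketone 4 being held as its O,O-difluoroboron chelate between the carbonyl and the ortho hydroxyl. DMF and MsCl then give a Vilsmeier-type iminium salt that attacks the benzylic carbon of the chelated enol (C2–C3) and gives enaminone 5. The ortho phenol oxygen adds to C2 of the enaminone in a 6-endo-trig oxa-Michael addition and dimethylamine is expelled (O1–C2), which closes ring C as the aromatic pyranone. The closest known reaction type is the one-pot boron trifluoride deoxybenzoin synthesis followed by Vilsmeier one-carbon cyclisation used for polyhydroxyisoflavones. No stereocentre is formed. The step needs C-acylation at C4 of resorcinol and not at C2 or on oxygen: C4 is ortho/para to both hydroxyls and unhindered, any aryl ester undergoes Fries rearrangement under the same conditions, the chelate deactivates the product toward a second acylation, and the bromophenol ring of 2 is too electron-poor to compete as a nucleophile in the acylation or the formylation.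

Step 2
Reactants: 6 3-(3-bromo-4-hydroxyphenyl)-7-hydroxy-4H-chromen-4-one
Product: 7 3-[3-bromo-4-(tert-butyldimethylsilyloxy)phenyl]-7-(tert-butyldimethylsilyloxy)-4H-chromen-4-one
Conditions: TBSCl (2.5 equiv), imidazole (5 equiv), DMF, 0 °C → rt
Reagents that add atoms: tert-butyldimethylsilyl chloride (TBSCl), CC(C)(C)[Si](C)(C)Cl
Why: Silylation of phenols with TBSCl/imidazole is fast for both the acidic 7-OH and the ortho-bromophenol, and masking the 4'-OH keeps the later ortho-alkynylphenol from cyclising to a benzofuran under Pd/Cu.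

Step 3
Reactants: 8 (R)-citronellal
Product: 10 (R)-3,7-dimethyloct-6-en-1-yne, via enol nonaflate 9 (not isolated)
Conditions: nonafluorobutane-1-sulfonyl fluoride (NfF, 1.3 equiv), P2-Et phosphazene base (2.4 equiv), DMF, −30 °C → rt; pentane extraction, careful distillation
Reagents that add atoms: none
Why: This is the known one-pot nonaflation–elimination of enolisable aldehydes, in which the phosphazene base enolises the aldehyde toward C2, NfF traps the enolate on oxygen as enol nonaflate 9 and a second equivalent of base removes the vinylic C2–H in an E2 loss of nonaflate to give the terminal alkyne; the C3 stereocentre is not deprotonated in either event and the acid-free medium avoids the carbonyl-ene cyclisation of citronellal, so the R centre of 8 should be carried over unchanged.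

Step 4
Reactants: 7 3-[3-bromo-4-(tert-butyldimethylsilyloxy)phenyl]-7-(tert-butyldimethylsilyloxy)-4H-chromen-4-one; 10 (R)-3,7-dimethyloct-6-en-1-yne (1.3 equiv)
Product: 11 7-(tert-butyldimethylsilyloxy)-3-{4-(tert-butyldimethylsilyloxy)-3-[(3R)-3,7-dimethyloct-6-en-1-yn-1-yl]phenyl}-4H-chromen-4-one
Conditions: Pd(PhCN)2Cl2 (3 mol%), [HP(t-Bu)3]BF4 (6 mol%), CuI (2 mol%), i-Pr2NH (2 equiv), degassed dioxane, rt → 45 °C
Reagents that add atoms: none
Why: Sonogashira coupling, in which the electron-rich tri-tert-butylphosphine–Pd(0) catalyst inserts into the hindered ortho-silyloxy C–Br bond at low temperature, the copper acetylide of 10 transmetalates and reductive elimination forms the C3'–C(sp) bond, while the silyl ethers, the chromone and the propargylic stereocentre are inert to the hindered amine.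

Step 5
Reactants: 11 7-(tert-butyldimethylsilyloxy)-3-{4-(tert-butyldimethylsilyloxy)-3-[(3R)-3,7-dimethyloct-6-en-1-yn-1-yl]phenyl}-4H-chromen-4-one
Product: 12 7-(tert-butyldimethylsilyloxy)-3-{4-(tert-butyldimethylsilyloxy)-3-[(1Z,3R)-3,7-dimethylocta-1,6-dien-1-yl]phenyl}-4H-chromen-4-one
Conditions: H2 (1 atm), Lindlar catalyst (Pd/CaCO3, Pb-poisoned), quinoline, EtOAc/hexane, rt, stopped at one equivalent of H2
Reagents that add atoms: none
Why: Lindlar semi-hydrogenation delivers one equivalent of H2 syn on the lead- and quinoline-poisoned palladium surface to give the Z-alkene, and the poisoned catalyst should not reduce the trisubstituted alkene, the chromone C2=C3 bond or the product styrene at a competitive rate; the allylic stereocentre is untouched.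

Step 6
Reactants: 12 7-(tert-butyldimethylsilyloxy)-3-{4-(tert-butyldimethylsilyloxy)-3-[(1Z,3R)-3,7-dimethylocta-1,6-dien-1-yl]phenyl}-4H-chromen-4-one
Product: 13 3-{3-[(1Z,3R)-3,7-dimethylocta-1,6-dien-1-yl]-4-hydroxyphenyl}-7-hydroxy-4H-chromen-4-one (CNP0200226.1)
Conditions: TBAF (2.5 equiv), AcOH (2.5 equiv), THF, 0 °C
Reagents that add atoms: none
Why: Fluoride-mediated desilylation with buffered TBAF cleaves both aryl Si–O bonds through pentacoordinate silicates under near-neutral conditions that leave the Z-styrene, the trisubstituted alkene and the chromone intact, which is why acid-labile protecting groups were avoided.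

**Compound list**

1 | resorcinol (benzene-1,3-diol) | Oc1cccc(O)c1 | starting material
2 | (3-bromo-4-hydroxyphenyl)acetic acid | OC(=O)Cc1ccc(O)c(Br)c1 | starting material
3 | N,N-dimethylformamide | CN(C)C=O | starting material
4 | 2-(3-bromo-4-hydroxyphenyl)-1-(2,4-dihydroxyphenyl)ethan-1-one (deoxybenzoin, present in the flask as its O,O-difluoroboron chelate) | O=C(Cc1ccc(O)c(Br)c1)c1ccc(O)cc1O | intermediate (not isolated)
5 | 2-(3-bromo-4-hydroxyphenyl)-1-(2,4-dihydroxyphenyl)-3-(dimethylamino)prop-2-en-1-one (enaminone, alkene geometry not defined) | CN(C)C=C(C(=O)c1ccc(O)cc1O)c1ccc(O)c(Br)c1 | intermediate (not isolated)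
6 | 3-(3-bromo-4-hydroxyphenyl)-7-hydroxy-4H-chromen-4-one (3'-bromodaidzein) | O=c1c(-c2ccc(O)c(Br)c2)coc2cc(O)ccc12 | intermediate
7 | 3-[3-bromo-4-(tert-butyldimethylsilyloxy)phenyl]-7-(tert-butyldimethylsilyloxy)-4H-chromen-4-one | CC(C)(C)[Si](C)(C)Oc1ccc2c(c1)occ(-c1ccc(O[Si](C)(C)C(C)(C)C)c(Br)c1)c2=O | intermediate
8 | (R)-citronellal [(3R)-3,7-dimethyloct-6-enal] | CC(C)=CCC[C@@H](C)CC=O | starting material
9 | (3R)-3,7-dimethylocta-1,6-dien-1-yl nonafluorobutane-1-sulfonate (enol nonaflate, E/Z mixture at C1=C2) | CC(C)=CCC[C@@H](C)C=COS(=O)(=O)C(F)(F)C(F)(F)C(F)(F)C(F)(F)F | intermediate (not isolated)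
10 | (R)-3,7-dimethyloct-6-en-1-yne | CC(C)=CCC[C@@H](C)C#C | intermediate
11 | 7-(tert-butyldimethylsilyloxy)-3-{4-(tert-butyldimethylsilyloxy)-3-[(3R)-3,7-dimethyloct-6-en-1-yn-1-yl]phenyl}-4H-chromen-4-one | CC(C)=CCC[C@@H](C)C#Cc1cc(-c2coc3cc(O[Si](C)(C)C(C)(C)C)ccc3c2=O)ccc1O[Si](C)(C)C(C)(C)C | intermediate
12 | 7-(tert-butyldimethylsilyloxy)-3-{4-(tert-butyldimethylsilyloxy)-3-[(1Z,3R)-3,7-dimethylocta-1,6-dien-1-yl]phenyl}-4H-chromen-4-one | CC(C)=CCC[C@@H](C)/C=C\c1cc(-c2coc3cc(O[Si](C)(C)C(C)(C)C)ccc3c2=O)ccc1O[Si](C)(C)C(C)(C)C | intermediate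
13 | 3-{3-[(1Z,3R)-3,7-dimethylocta-1,6-dien-1-yl]-4-hydroxyphenyl}-7-hydroxy-4H-chromen-4-one | CC(C)=CCC[C@@H](C)/C=C\c1cc(-c2coc3cc(O)ccc3c2=O)ccc1O | target

**Step count**

Total steps: 6. Longest linear sequence: 5 steps (1 → 2 → 4 → 5 → 6); the alkyne branch (step 3) joins at step 4.

**Steps most likely to fail, with fallbacks**

Step 3. The E-configured enol nonaflate can only eliminate syn and may do so slowly. Prolonged exposure of the product to the strong base could then cause propargyl–allenyl isomerisation and erode the C3 centre, and the volatile alkyne can be lost on isolation. The fallback sets out from 8 and returns at 10, and uses no vinyl sulfonate and no strong base.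
- L-Proline-catalysed α-aminoxylation of 8 with nitrosobenzene, followed in the same flask by NaBH4, should give (2R,3R)-3,7-dimethyl-2-[(phenylamino)oxy]oct-6-en-1-ol F1. The C2 configuration is immaterial.
- N–O cleavage with Zn/AcOH should give (2R,3R)-3,7-dimethyloct-6-ene-1,2-diol F2.
- NaIO4 in THF/water cleaves the glycol, removing the old C1, to give (R)-2,6-dimethylhept-5-enal F3, which is used crude.
- Seyferth–Gilbert homologation with the Ohira–Bestmann reagent (K2CO3, MeOH, 0 °C) adds one carbon back and gives alkyne 10.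

Step 4. Oxidative addition at the hindered, electron-rich bromide may be sluggish, the alkyne may dimerise oxidatively on copper, or the O4' silyl group may be lost and the resulting ortho-alkynylphenol may cycloisomerise to a benzofuran. The fallback sets out from 10 and 7 and returns at 12, so it also bypasses step 5.
- Rhodium-catalysed trans-hydroboration of 10 ([Rh(cod)Cl]2, P(i-Pr)3, Et3N, pinacolborane, cyclohexane, rt) should give 2-[(1Z,3R)-3,7-dimethylocta-1,6-dien-1-yl]-4,4,5,5-tetramethyl-1,3,2-dioxaborolane F4.
- Stereoretentive Suzuki–Miyaura coupling of F4 with bromide 7 (Pd(OAc)2/SPhos, K3PO4, THF/H2O, 40 °C) gives 12 directly.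

Step 5. The hydrogenation may run on to the saturated chain, stall because of the flanking silyl ether, or isomerise the Z-alkene to E on palladium. The fallback sets out from 7 and 10 and returns at 12, with the alkene geometry fixed before the C–C bond is made.
- Miyaura borylation of 7 (B2pin2, Pd(dppf)Cl2, KOAc, dioxane, 85 °C) should give 7-(tert-butyldimethylsilyloxy)-3-[4-(tert-butyldimethylsilyloxy)-3-(4,4,5,5-tetramethyl-1,3,2-dioxaborolan-2-yl)phenyl]-4H-chromen-4-one F5.
- Alkyne 10 is lithiated (n-BuLi, THF, −78 °C) and iodinated with I2 to (R)-1-iodo-3,7-dimethyloct-6-en-1-yne F6.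
- Diimide reduction of F6 (o-nitrobenzenesulfonyl hydrazide, Et3N, THF/i-PrOH) gives (1Z,3R)-1-iodo-3,7-dimethylocta-1,6-diene F7.
- Suzuki–Miyaura coupling of F5 with F7 (Pd(PPh3)4, aq. K3PO4, THF, rt → 40 °C) proceeds with retention of alkene geometry and gives 12.

**Further compounds**

F1 | step 3 | (2R,3R)-3,7-dimethyl-2-[(phenylamino)oxy]oct-6-en-1-ol | OC[C@H](ONc1ccccc1)[C@H](C)CCC=C(C)C
F2 | step 3 | (2R,3R)-3,7-dimethyloct-6-ene-1,2-diol | OC[C@H](O)[C@H](C)CCC=C(C)C
F3 | step 3 | (R)-2,6-dimethylhept-5-enal | O=C[C@H](C)CCC=C(C)C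
F4 | step 4 | 2-[(1Z,3R)-3,7-dimethylocta-1,6-dien-1-yl]-4,4,5,5-tetramethyl-1,3,2-dioxaborolane | CC(C)=CCC[C@@H](C)/C=C\B1OC(C)(C)C(C)(C)O1
F5 | step 5 | 7-(tert-butyldimethylsilyloxy)-3-[4-(tert-butyldimethylsilyloxy)-3-(4,4,5,5-tetramethyl-1,3,2-dioxaborolan-2-yl)phenyl]-4H-chromen-4-one | CC(C)(C)[Si](C)(C)Oc1ccc2c(c1)occ(-c1ccc(O[Si](C)(C)C(C)(C)C)c(B3OC(C)(C)C(C)(C)O3)c1)c2=O
F6 | step 5 | (R)-1-iodo-3,7-dimethyloct-6-en-1-yne | CC(C)=CCC[C@@H](C)C#CI
F7 | step 5 | (1Z,3R)-1-iodo-3,7-dimethylocta-1,6-diene | CC(C)=CCC[C@@H](C)/C=C\I
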